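- At late times I wanted one number first: how much other capture product stands in the flask at 6.0 h, since target in the earlier runs read no higher than 1.7%.

| setting | north-west | west | north-east | flask |
|---|---|---|---|---|
| starting material | 0.50 M | 2 M | 1 M | 1.0 M |
| first nucleophile | 2 M | 2 M | 2 M | 2.00 M |
| second nucleophile | 0.90 M | 0.90 M | 0.90 M | 0.900 M |
| protic impurity | 0.050 M | 0.050 M | 0.075 M | 0.0500 M |
| remark | run made earlier | run made earlier | run made earlier |  |
| time |  |  |  | 6.0 h |

| run | time / h | other capture product / % | target / % | starting material / % |
|---|---|---|---|---|
| north-west | 0.250 | 3.9 | 1.3 | 87.5 |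
| north-west | 0.417 | 6.9 | 0 | 83.8 |
| north-west | 0.667 | 9.0 | 0 | 80.6 |
| north-west | 1.00 | 14.5 | 1.7 | 76.1 |
| north-west | 1.50 | 21.5 | 0.5 | 69.0 |
| north-west | 2.50 | 29.5 | 0 | 60.2 |
| north-west | 4.00 | 41.2 | 0.1 | 45.8 |
| west | 0.500 | 8.4 | 0.6 | 87.8 |
| west | 1.00 | 14.8 | 0 | 82.7 |
| west | 1.50 | 18.9 | 0.6 | 79.0 |
| west | 2.00 | 21.8 | 0.1 | 75.9 |
| west | 2.50 | 24.3 | 0.2 | 73.2 |
| west | 3.00 | 26.3 | 0.9 | 66.6 |
| west | 4.00 | 30.8 | 1.4 | 62.9 |
| north-east | 0.333 | 5.1 | 1.5 | 86.2 |
| north-east | 0.833 | 13.4 | 1.0 | 79.7 |
| north-east | 1.50 | 19.7 | 0 | 71.7 |
| north-east | 2.50 | 27.4 | 0.6 | 63.4 |
| north-east | 4.00 | 38.6 | 0 | 53.1 |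

(readings scatter by 1 percentage point)

- the analysis behind the earlier runs scatters by 1 percentage point, standard deviation

1. ratio of other capture product to target at 4.0 min
2. ratio of other capture product to target at 30 min
3. ratio of other capture product to target at 6.0 h
4. which of other capture product and target there is more of at 6.0 h

- The north-east run was short in its balance by 0.0830 M at 4.00 h, against 0.075 M of protic impurity charged, so I took the impurity as destroying its own molar amount of starting material and called what stays a = charge minus impurity.
- I assumed capture runs at k_c[A][D], with k_c a constant, A the starting material and D the second nucleophile, and integrated that second-order law over each run.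
- First way: the north-west run, with second nucleophile in excess, had formed 0.206 M of other capture product by the reading at 4.00 h, which gave k_c = 0.196 /M/h.
- Second way: in the west run the second nucleophile was the limiting reagent and, reckoned from the other capture product read at 4.00 h, stood at 31.6% of its charge, which gave k_c = 0.184 /M/h.
- The two ways differ in which reagent is the limiting one, yet their ratio was 1.07, so I trusted their mean as the capture constant k_c, the capture rate per molar of starting material and per molar of second nucleophile: 0.190 /M/h.
- For the flask, a was 0.950 M, and the same law left 0.476 M of starting material at 6.0 h, so I reckoned 47.4% of other capture product.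
- Dividing by the highest target reading of the earlier runs, I committed to a ratio of other capture product to target above 27.9 at 6.0 h in the flask.
- At 4.0 min my capture was 1.14% against a scatter of 1 percentage point, so I committed to no early ratio.
- The forecast gave 100, 100 and 100 at the three times, with other capture product ahead, saying “I assume a roughly constant ratio near 100”.
- The flask gave ratios of 2.36, 15.1 and 173, with 47.6% of other capture product beside my 47.4%, and 0.275% of target.

    starting material ⇌ intermediate (K = 0.00210, k = 3.30 /h)
    first nucleophile + intermediate ⇌ target (K = 1.50 /M, k = 41.0 /M/h)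
    second nucleophile + intermediate → other capture product (k = 98.0 /M/h)
    starting material + protic impurity → quenched substrate (k = 8.20 /M/h)
    second nucleophile + target → over-reaction product (k = 0.940 /M/h)

- For the neighbouring flask, charged with 2.2 M of second nucleophile, the same 0.190 /M/h and a left 0.145 M of starting material at 6.0 h, which meant 80.5% of other capture product.
- At 6.0 h that neighbouring flask gave 14.4% of starting material, 78.4% of other capture product and a ratio of other capture product to target of 990.

The runs come from a simulation for substances that don't exist; scatter was added.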